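Ring positions are written as ring letter plus number (position A1 = carbon 1 of ring A). The labels "compound A1" to "compound A7" denote compounds of the routes that were turned down and are always preceded by the word "compound".

## Analysis of the target

Pseudopentafuhalol D (18) is a linear chain of five benzene rings, A to E, joined only by four diaryl ether oxygens (A4–O–B2, B1–O–C1, C5–O–D1, D6–O–E1) and carrying thirteen free phenolic hydroxyls. The hydroxyls sit at A1, A3, A5, at B4, B6, at C3, C4, at D3, D4, D5 and at E3, E4, E5. There is no stereocentre and no stable chiral axis, so stereocontrol plays no part. The catechol of ring C and the pyrogallol units of rings D and E are oxidised by air, above all in base, so the free polyphenol can appear only in the last step. The difficulty is the placement of seventeen oxygen substituents on electron-rich rings, together with crowding: three of the four ether links have one terminus (A4, B1, D6) flanked by two oxygenated carbons. The strategy rests on positions A1 and B4, the only oxygenated carbons with a CH on both sides. Without these two oxygens, rings A and B are plain 1,2,3-trioxygenated benzenes, and A1 and B4 are the only aromatic C–H bonds of the whole pentaaryl ether that have no ortho substituent.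

## Retrosynthetic reasoning

**18 to 17.** The eleven O–CH3 bonds are cut. Methyl ethers are small enough not to disturb a sterically governed step, and they survive copper catalysis, peracid and iridium catalysis. The forward step is a boron trihalide ether cleavage, which cannot break the aryl–O–aryl links because neither carbon of such a link is open to SN2 attack.

**17 to 15, through 16.** The A1–O and B4–O bonds are cut. They are chosen because their carbons alone have hydrogen on both neighbours. Removing them turns the phloroglucinol-type rings A and B into 1,2,3-trioxygenated rings that come from catalogue compounds and are easier to couple. The forward reaction has to pick two of eleven aromatic C–H bonds. Sterically controlled iridium-catalysed borylation to bis(boronate) 16, followed by peroxide oxidation in the same flask, does this.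

**15 to 5 and 14.** The B1–O–C1 ether is cut on the ring C side. This divides the molecule into two halves of similar size. C1 lies between two CH groups, so the bromide 14 is an unhindered electrophile, whereas B1 lies between two oxygenated carbons and could only serve as the phenol. The forward step is an Ullmann ether synthesis with the hindered phenol 5.

**5 to 3 (through formate 4), then to 1 and 2.** The B1 hydroxyl is traced back to a formyl group, to be exchanged for oxygen by Baeyer–Villiger oxidation. The same formyl group activates the neighbouring fluoride of 2, so the most crowded ether, A4–O–B2, is made by nucleophilic aromatic substitution with the phenoxide of 1 and needs no metal. The cut is on the B2 side because A4 is flanked on both sides and could not act as the electrophile.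

**14 to 10 and 13.** The C5–O–D1 ether is cut on the ring C side. Ring C then becomes the 1,5-dihalide 13, with iodine at C5 for this coupling and bromine at C1 held back for the union with 5. The phenol 10 has only one ortho substituent at D1, so the more hindered halide meets the less hindered phenol.

**10 to 8 (through formate 9), then to 6 and 7.** The same aldehyde device is used again. The D1 hydroxyl comes from a formyl group, and the D6–O–E1 ether is formed at a bromide that the ortho formyl group activates. D6 is flanked by two substituents and is better as the electrophile than as the phenol; ring E enters as the unhindered phenol 6.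

**13 to 12, then to 11.** The O–CH3 bond and the C–I bond are cut. Iodination of 11 can only go ortho to the hydroxyl, since the para position holds bromine, and methylation then gives the dihalide.

## Alternatives that were turned down

**Alternative 1:** Ring A is built from a chain. The bond between carbon A4 (the aryloxy-bearing carbon) and carbon A3 is cut, which opens the ring to the triketide compound A2, methyl 6-[2-(benzyloxy)-3,5-dimethoxyphenoxy]-3,5-dioxohexanoate.
- Forward key step: base forms the carbanion at the aryloxy-substituted terminus, intramolecular Claisen condensation on the ester closes the ring, and enolisation gives compound A1, 2-[2-(benzyloxy)-3,5-dimethoxyphenoxy]benzene-1,3,5-triol.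
- For it: all three oxygens of ring A, the one at position A1 included, come from carbonyl groups with no regiochemical question and no transition metal. On this point it is stronger than the chosen route, which depends on a late C–H functionalisation.
- Against it: the reacting carbon is the least acidic methylene of the chain, so a polyanion is needed, and 3,5-dioxo esters usually close through oxygen to a 4-hydroxy-2-pyrone. Compound A1 has three free hydroxyls that must be capped before the benzyl group can be exchanged for ring C. The 1,2,3,5-tetraoxygenated ring B must already be present in compound A2, so the harder ring is moved into the starting material, not solved.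
- Comparison: the chosen route takes ring A from 1 without a step, adds the A1 oxygen in the same operation as the B4 oxygen, and is shorter by several steps.

**Alternative 2:** Ring B is made from a pyrone. The B1–B6 bond is cut and the ring is traced to compound A4, 6-{[3-(benzyloxy)-4,5-dimethoxyphenoxy]methyl}-4-methoxy-2H-pyran-2-one.
- Forward key step: with Mg(OMe)2 in methanol, methoxide opens the lactone to a chelated keto ester, the aryloxy-substituted carbanion attacks the ester carbonyl, and aromatisation gives compound A3, 2-[3-(benzyloxy)-4,5-dimethoxyphenoxy]-5-methoxybenzene-1,3-diol.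
- For it: the hindered B1–O–C1 ether is in place before ring B exists, and the B4 oxygen is present from the start as a methyl ether. Here it is at least as strong as the chosen route.
- Against it: compound A3 is symmetric about the B1–B4 axis, so its two hydroxyls are equivalent, yet the target needs one of them (B2) arylated by ring A and the other (B6) left alone. That mono-arylation pairs a crowded phenol with a 2,4,6-trioxygenated, doubly ortho-substituted aryl halide, the least favourable case for an Ullmann coupling, and would give statistical mixtures.
- Comparison: the chosen route forms the same A4–O–B2 bond in step 1 by metal-free substitution of an activated fluoride, with ring A as the nucleophile and no symmetry problem, and it treats rings A and B together.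

**Alternative 3:** Ring D is made from compound A7 (dimethyl squarate). The D6–D1 bond is cut. The precursor is compound A6, racemic 4-[(Z)-2-(5-benzyloxy-2,3-dimethoxyphenoxy)ethenyl]-2,3,4-trimethoxycyclobut-2-en-1-one, from addition of a 2-aryloxyvinyl-lithium to compound A7 and O-methylation.
- Forward key step: on heating, the four-membered ring opens to a vinylketene with the aryloxyvinyl group turned inward, 6π electrocyclisation closes the six-membered ring, and tautomerisation gives compound A5, 6-(5-benzyloxy-2,3-dimethoxyphenoxy)-2,3,4-trimethoxyphenol, free only at D6.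
- For it: the five contiguous oxygens of ring D are placed with full regiocontrol, and D6 is set apart from the methoxy positions without a protecting-group step. In certainty of substitution pattern it equals the chosen route.
- Against it: the free D6 hydroxyl, flanked by a methoxy and an aryloxy group, must then be arylated with an electron-rich ring E halide. This is the less favourable polarity compared with step 3, where D6 is the electrophile and is activated by the formyl group. 2-Aryloxyvinyl anions also tend to lose aryloxide by β-elimination.
- Comparison: three steps from compound A7 give a ring whose substitution pattern can be bought as 7. The alternative also does nothing for rings A and B, where the two isolated hydroxyls lie and where the chosen strategy makes its simplification.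

Key step: step 9

Assumption: 2-bromo-3,4,5-trimethoxybenzaldehyde (7) and 4-bromo-2-methoxyphenol (11) are treated as catalogue compounds; all copper- and iridium-catalysed steps are run under argon.

## Route

Step 1
Reactants: 1 2,6-dimethoxyphenol; 2 2-fluoro-6-methoxybenzaldehyde
Product: 3 2-(2,6-dimethoxyphenoxy)-6-methoxybenzaldehyde
Conditions: K2CO3, DMF, 120 °C
Reagents that add atoms: none
Why: Nucleophilic aromatic substitution; the ortho formyl group stabilises the Meisenheimer intermediate, the 6-methoxy group is meta to the reacting carbon and does not deactivate it, and the hindered but electron-rich phenoxide of 1 is a competent nucleophile in a dipolar aprotic solvent.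

Step 2
Reactants: 3 2-(2,6-dimethoxyphenoxy)-6-methoxybenzaldehyde
Product: 5 2-(2,6-dimethoxyphenoxy)-6-methoxyphenol (ring AB phenol), via aryl formate 4 (not isolated)
Conditions: mCPBA, CH2Cl2, 0 °C to rt; aq. Na2S2O3/NaHCO3 wash; then K2CO3 (cat.), MeOH, rt
Reagents that add atoms: mCPBA (3-chloroperoxybenzoic acid), SMILES O=C(OO)c1cccc(Cl)c1
Why: Baeyer–Villiger (Dakin-type) oxidation; in the Criegee intermediate the aryl group, made electron-rich by two ortho oxygen substituents, migrates in preference to hydrogen to give formate 4, which mild methanolysis cleaves to 5. The ethers are inert to the peracid at this temperature.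

Step 3
Reactants: 6 3,4,5-trimethoxyphenol; 7 2-bromo-3,4,5-trimethoxybenzaldehyde
Product: 8 3,4,5-trimethoxy-2-(3,4,5-trimethoxyphenoxy)benzaldehyde
Conditions: CuI (10 mol%), N,N-dimethylglycine hydrochloride (30 mol%), Cs2CO3, dioxane, 100 °C
Reagents that add atoms: none
Why: Ullmann diaryl ether synthesis; the ortho formyl group speeds oxidative addition of the C–Br bond to the copper phenoxide (monovalent copper) and so offsets the ortho methoxy group, and 6 is an unhindered phenol. The pairing of a 2-bromo-3,4,5-trialkoxy carbonyl arene with a phenol is classical for this reaction.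

Step 4
Reactants: 8 3,4,5-trimethoxy-2-(3,4,5-trimethoxyphenoxy)benzaldehyde
Product: 10 3,4,5-trimethoxy-2-(3,4,5-trimethoxyphenoxy)phenol (ring DE phenol), via aryl formate 9 (not isolated)
Conditions: mCPBA, CH2Cl2, 0 °C to rt; aq. Na2S2O3/NaHCO3 wash; then K2CO3 (cat.), MeOH, rt
Reagents that add atoms: mCPBA (3-chloroperoxybenzoic acid), SMILES O=C(OO)c1cccc(Cl)c1
Why: Baeyer–Villiger oxidation as in step 2; the migrating ring carries an ortho aryloxy and a para methoxy donor, so aryl migration to formate 9 should dominate, and methanolysis then frees the D1 hydroxyl.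

Step 5
Reactants: 11 4-bromo-2-methoxyphenol
Product: 12 4-bromo-2-iodo-6-methoxyphenol
Conditions: N-iodosuccinimide, TsOH·H2O (10 mol%), MeCN, 0 °C to rt
Reagents that add atoms: N-iodosuccinimide, SMILES O=C1CCC(=O)N1I
Why: Electrophilic aromatic iodination; the free hydroxyl is the strongest activating group and its para position is blocked by bromine, so iodine should enter at the one free ortho position.

Step 6
Reactants: 12 4-bromo-2-iodo-6-methoxyphenol
Product: 13 5-bromo-1-iodo-2,3-dimethoxybenzene
Conditions: MeI, K2CO3, acetone, reflux
Reagents that add atoms: iodomethane, SMILES CI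
Why: Williamson O-methylation of the phenoxide by SN2 on MeI; both aryl halides are inert under these conditions.

Step 7
Reactants: 10 3,4,5-trimethoxy-2-(3,4,5-trimethoxyphenoxy)phenol; 13 5-bromo-1-iodo-2,3-dimethoxybenzene (1.5 equiv)
Product: 14 1-(5-bromo-2,3-dimethoxyphenoxy)-3,4,5-trimethoxy-2-(3,4,5-trimethoxyphenoxy)benzene (ring CDE bromide)
Conditions: CuI (10 mol%), picolinic acid (20 mol%), K3PO4, DMSO, 80 °C
Reagents that add atoms: none
Why: Ullmann ether synthesis with halogen discrimination; oxidative addition of C–I to the ligated copper phenoxide (monovalent copper) is much faster than that of C–Br, so at moderate temperature and with 13 in excess the phenol 10 should be arylated at C5 while the C1 bromide is kept for step 8.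

Step 8
Reactants: 5 2-(2,6-dimethoxyphenoxy)-6-methoxyphenol; 14 ring CDE bromide
Product: 15 1-{5-[2-(2,6-dimethoxyphenoxy)-6-methoxyphenoxy]-2,3-dimethoxyphenoxy}-3,4,5-trimethoxy-2-(3,4,5-trimethoxyphenoxy)benzene (permethylated pentaaryl ether lacking the A1 and B4 oxygens)
Conditions: CuI (20 mol%), picolinic acid (40 mol%), K3PO4, DMSO, 105 °C
Reagents that add atoms: none
Why: Ullmann ether synthesis; picolinic acid-ligated copper is known to couple 2,6-disubstituted phenols with aryl bromides. The C1–Br of 14 has hydrogen on both sides, so the steric load lies on the phenoxide side only.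

Step 9
Reactants: 15 permethylated pentaaryl ether lacking the A1 and B4 oxygens
Product: 17 undeca-O-methyl pseudopentafuhalol D (hydroxyls free at A1 and B4), via bis(pinacol boronate) 16 (not isolated)
Conditions: [Ir(OMe)(cod)]2 (5 mol%), 4,4'-di-tert-butyl-2,2'-bipyridine (10 mol%), B2pin2 (3 equiv), THF, 80 °C; then aq. NaOH, 30% H2O2, 0 °C to rt
Reagents that add atoms: hydrogen peroxide, SMILES OO (supplies the A1 and B4 oxygens of 17); bis(pinacolato)diboron, SMILES CC1(C)OB(OC1(C)C)B1OC(C)(C)C(C)(C)O1 (supplies the boronate groups of 16, lost again on oxidation)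
Why: [Ir(OMe)(cod)]2, the bipyridine and B2pin2 form a tris(boryl) complex of trivalent iridium with one free site; it cleaves an aryl C–H bond by oxidative addition, the aryl boronate leaves by C–B reductive elimination, and B2pin2 restores the tris(boryl) species with release of HBpin. The closest known reaction type is the borylation of 1,2,3-trisubstituted benzenes at C5 under steric control with oxidation of the boronate to the phenol in the same flask. The selectivity needed is among eleven aromatic C–H bonds: nine of them (A2, A6, B3, B5, C2, C6, D2, E2, E6) have an oxygen substituent on at least one neighbouring carbon and are shielded from the crowded iridium centre, and only A1 and B4 have hydrogen on both sides. The bipyridine ligand leaves no site for chelation by an ether oxygen, so no ortho-directed pathway should compete. Excess B2pin2 drives both rings to 16. Hydroperoxide then adds to each boron and the aryl group shifts from boron to oxygen, which places the new C–O bond exactly where the C–B bond was. No ring is closed and no stereocentre is formed.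

Step 10
Reactants: 17 undeca-O-methyl pseudopentafuhalol D
Product: 18 pseudopentafuhalol D
Conditions: BBr3 (25 equiv), CH2Cl2, −78 °C to rt; then degassed H2O, 0 °C, under argon
Reagents that add atoms: none
Why: Lewis acid ether cleavage; BBr3 binds each methoxy oxygen and bromide removes the methyl group by SN2, while the aryl–O–aryl bonds offer no carbon open to SN2 attack and should survive. Hydrolysis of the aryl borates with exclusion of air should release 18.

## Compound list

1 | 2,6-dimethoxyphenol | COc1cccc(OC)c1O | starting material
2 | 2-fluoro-6-methoxybenzaldehyde | COc1cccc(F)c1C=O | starting material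
3 | 2-(2,6-dimethoxyphenoxy)-6-methoxybenzaldehyde | COc1cccc(OC)c1Oc1cccc(OC)c1C=O | intermediate
4 | 2-(2,6-dimethoxyphenoxy)-6-methoxyphenyl formate | COc1cccc(OC)c1Oc1cccc(OC)c1OC=O | intermediate
5 | 2-(2,6-dimethoxyphenoxy)-6-methoxyphenol | COc1cccc(OC)c1Oc1cccc(OC)c1O | intermediate
6 | 3,4,5-trimethoxyphenol | COc1cc(O)cc(OC)c1OC | starting material
7 | 2-bromo-3,4,5-trimethoxybenzaldehyde | COc1cc(C=O)c(Br)c(OC)c1OC | starting material
8 | 3,4,5-trimethoxy-2-(3,4,5-trimethoxyphenoxy)benzaldehyde | COc1cc(C=O)c(Oc2cc(OC)c(OC)c(OC)c2)c(OC)c1OC | intermediate
9 | 3,4,5-trimethoxy-2-(3,4,5-trimethoxyphenoxy)phenyl formate | COc1cc(OC=O)c(Oc2cc(OC)c(OC)c(OC)c2)c(OC)c1OC | intermediate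
10 | 3,4,5-trimethoxy-2-(3,4,5-trimethoxyphenoxy)phenol | COc1cc(O)c(Oc2cc(OC)c(OC)c(OC)c2)c(OC)c1OC | intermediate
11 | 4-bromo-2-methoxyphenol | COc1cc(Br)ccc1O | starting material
12 | 4-bromo-2-iodo-6-methoxyphenol | COc1cc(Br)cc(I)c1O | intermediate
13 | 5-bromo-1-iodo-2,3-dimethoxybenzene | COc1cc(Br)cc(I)c1OC | intermediate
14 | 1-(5-bromo-2,3-dimethoxyphenoxy)-3,4,5-trimethoxy-2-(3,4,5-trimethoxyphenoxy)benzene | COc1cc(Br)cc(Oc2cc(OC)c(OC)c(OC)c2Oc2cc(OC)c(OC)c(OC)c2)c1OC | intermediate
15 | 1-{5-[2-(2,6-dimethoxyphenoxy)-6-methoxyphenoxy]-2,3-dimethoxyphenoxy}-3,4,5-trimethoxy-2-(3,4,5-trimethoxyphenoxy)benzene | COc1cccc(OC)c1Oc1cccc(OC)c1Oc1cc(OC)c(OC)c(Oc2cc(OC)c(OC)c(OC)c2Oc2cc(OC)c(OC)c(OC)c2)c1 | intermediate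
16 | bis(pinacol boronate) of 15, boron at A1 and B4 | COc1cc(B2OC(C)(C)C(C)(C)O2)cc(OC)c1Oc1cc(B2OC(C)(C)C(C)(C)O2)cc(OC)c1Oc1cc(OC)c(OC)c(Oc2cc(OC)c(OC)c(OC)c2Oc2cc(OC)c(OC)c(OC)c2)c1 | intermediate
17 | 4-[2-{3,4-dimethoxy-5-[3,4,5-trimethoxy-2-(3,4,5-trimethoxyphenoxy)phenoxy]phenoxy}-5-hydroxy-3-methoxyphenoxy]-3,5-dimethoxyphenol (undeca-O-methyl pseudopentafuhalol D) | COc1cc(O)cc(OC)c1Oc1cc(O)cc(OC)c1Oc1cc(OC)c(OC)c(Oc2cc(OC)c(OC)c(OC)c2Oc2cc(OC)c(OC)c(OC)c2)c1 | intermediate
18 | pseudopentafuhalol D | Oc1cc(O)c(Oc2cc(O)cc(O)c2Oc2cc(O)c(O)c(Oc3cc(O)c(O)c(O)c3Oc3cc(O)c(O)c(O)c3)c2)c(O)c1 | target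

## Step count and risk

Total step count: 10. Longest linear sequence: 6 steps (steps 3, 4, 7, 8, 9, 10; the branch through steps 5 and 6 is equally long). The route is convergent, with three branches that meet in steps 7 and 8.

**Step 9 (key step).**
- What may go wrong: the second borylation may stall, because the catalyst turns over slowly on electron-rich arenes and the large polyether may bind iridium, so that mono- and diborylated material form side by side. The electron-rich 4-aryloxyphenols may also be over-oxidised in alkaline peroxide.
- Fallback: the same twofold borylation–oxidation is moved to the small ring AB unit. It sets out from 5 and comes back at 18. Phenol 5 is protected at B1 (NaH, MOMCl, THF) to give 1-(2,6-dimethoxyphenoxy)-3-methoxy-2-(methoxymethoxy)benzene F1. Borylation under the step 9 conditions gives the bis(pinacol boronate) F2, which is oxidised in the same flask to 4-[5-hydroxy-3-methoxy-2-(methoxymethoxy)phenoxy]-3,5-dimethoxyphenol F3. MeI and K2CO3 give 1,5-dimethoxy-2-(methoxymethoxy)-3-(2,4,6-trimethoxyphenoxy)benzene F4, and HCl in MeOH removes the acetal to give 2,4-dimethoxy-6-(2,4,6-trimethoxyphenoxy)phenol F5. Coupling of F5 with 14 as in step 8 gives trideca-O-methyl pseudopentafuhalol D F6, and BBr3 as in step 10 gives 18.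

**Step 7.**
- What may go wrong: loss of halogen discrimination. The C5 iodide is shielded by its ortho methoxy group while the C1 bromide is unhindered, so some oxidative addition at bromine, double arylation or reductive loss of iodine may occur.
- Fallback: ring C is coupled without its second halogen, and the bromine is introduced afterwards at the only unhindered C–H. It sets out from 10 and comes back at 14. Phenol 10 and purchased 1-bromo-2,3-dimethoxybenzene (COc1cccc(Br)c1OC) are coupled with CuI, picolinic acid and K3PO4 in DMSO at 110 °C to give 1-(2,3-dimethoxyphenoxy)-3,4,5-trimethoxy-2-(3,4,5-trimethoxyphenoxy)benzene F7. Iridium-catalysed borylation ([Ir(OMe)(cod)]2, the same bipyridine, B2pin2) at position C1 gives the pinacol boronate F8. CuBr2 in MeOH/H2O at 80 °C replaces boron by bromine and gives 14.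

**Step 8.**
- What may go wrong: slow C–O bond formation at copper for the doubly ortho-substituted phenoxide, so that loss of bromine from 14 by reduction and oxidation of the phenol take over at the temperature needed.
- Fallback: the roles at ring C are reversed to an oxidative coupling at room temperature. It sets out from 14 and comes back at 15. Bromine–lithium exchange (n-BuLi, THF, −78 °C), B(OiPr)3 and aqueous HCl give {3,4-dimethoxy-5-[3,4,5-trimethoxy-2-(3,4,5-trimethoxyphenoxy)phenoxy]phenyl}boronic acid F9. Chan–Lam coupling of F9 with 5 (Cu(OAc)2, a divalent copper salt, pyridine, 4 Å molecular sieves, CH2Cl2, air, rt), a reaction known to tolerate 2,6-disubstituted phenols, gives 15.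

**Step 10.**
- What may go wrong: incomplete cleavage of some of the eleven methyl ethers when borate chelates of the pyrogallol units precipitate, and air oxidation of the catechol and pyrogallol rings during isolation.
- Fallback: the polyphenol is purified as a stable derivative. It sets out from 17 and comes back at 18. After BBr3 treatment the crude product is acetylated directly (Ac2O, pyridine, DMAP) to trideca-O-acetyl pseudopentafuhalol D F10, which can be chromatographed and freed from partly methylated material. Acid-catalysed methanolysis (HCl in MeOH, argon, rt) then releases 18 without exposure to base.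

## Further compounds

F1 | step 9 | 1-(2,6-dimethoxyphenoxy)-3-methoxy-2-(methoxymethoxy)benzene | COCOc1c(OC)cccc1Oc1c(OC)cccc1OC
F2 | step 9 | bis(pinacol boronate) of F1, boron at A1 and B4 | COCOc1c(OC)cc(B2OC(C)(C)C(C)(C)O2)cc1Oc1c(OC)cc(B2OC(C)(C)C(C)(C)O2)cc1OC
F3 | step 9 | 4-[5-hydroxy-3-methoxy-2-(methoxymethoxy)phenoxy]-3,5-dimethoxyphenol | COCOc1c(OC)cc(O)cc1Oc1c(OC)cc(O)cc1OC
F4 | step 9 | 1,5-dimethoxy-2-(methoxymethoxy)-3-(2,4,6-trimethoxyphenoxy)benzene | COCOc1c(OC)cc(OC)cc1Oc1c(OC)cc(OC)cc1OC
F5 | step 9 | 2,4-dimethoxy-6-(2,4,6-trimethoxyphenoxy)phenol | Oc1c(OC)cc(OC)cc1Oc1c(OC)cc(OC)cc1OC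
F6 | step 9 | trideca-O-methyl pseudopentafuhalol D | COc1cc(OC)cc(OC)c1Oc1cc(OC)cc(OC)c1Oc1cc(OC)c(OC)c(Oc2cc(OC)c(OC)c(OC)c2Oc2cc(OC)c(OC)c(OC)c2)c1
F7 | step 7 | 1-(2,3-dimethoxyphenoxy)-3,4,5-trimethoxy-2-(3,4,5-trimethoxyphenoxy)benzene | COc1cccc(Oc2cc(OC)c(OC)c(OC)c2Oc2cc(OC)c(OC)c(OC)c2)c1OC
F8 | step 7 | 2-{3,4-dimethoxy-5-[3,4,5-trimethoxy-2-(3,4,5-trimethoxyphenoxy)phenoxy]phenyl}-4,4,5,5-tetramethyl-1,3,2-dioxaborolane | COc1cc(B2OC(C)(C)C(C)(C)O2)cc(Oc2cc(OC)c(OC)c(OC)c2Oc2cc(OC)c(OC)c(OC)c2)c1OC
F9 | step 8 | {3,4-dimethoxy-5-[3,4,5-trimethoxy-2-(3,4,5-trimethoxyphenoxy)phenoxy]phenyl}boronic acid | COc1cc(B(O)O)cc(Oc2cc(OC)c(OC)c(OC)c2Oc2cc(OC)c(OC)c(OC)c2)c1OC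
F10 | step 10 | trideca-O-acetyl pseudopentafuhalol D | CC(=O)Oc1cc(OC(C)=O)c(Oc2cc(OC(C)=O)cc(OC(C)=O)c2Oc2cc(OC(C)=O)c(OC(C)=O)c(Oc3cc(OC(C)=O)c(OC(C)=O)c(OC(C)=O)c3Oc3cc(OC(C)=O)c(OC(C)=O)c(OC(C)=O)c3)c2)c(OC(C)=O)c1
A1 | alternative 1 | 2-[2-(benzyloxy)-3,5-dimethoxyphenoxy]benzene-1,3,5-triol | Oc1cc(O)c(Oc2cc(OC)cc(OC)c2OCc2ccccc2)c(O)c1
A2 | alternative 1 | methyl 6-[2-(benzyloxy)-3,5-dimethoxyphenoxy]-3,5-dioxohexanoate | COC(=O)CC(=O)CC(=O)COc1cc(OC)cc(OC)c1OCc1ccccc1
A3 | alternative 2 | 2-[3-(benzyloxy)-4,5-dimethoxyphenoxy]-5-methoxybenzene-1,3-diol | COc1cc(O)c(Oc2cc(OC)c(OC)c(OCc3ccccc3)c2)c(O)c1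
A4 | alternative 2 | 6-{[3-(benzyloxy)-4,5-dimethoxyphenoxy]methyl}-4-methoxy-2H-pyran-2-one | COC1=CC(=O)OC(COc2cc(OC)c(OC)c(OCc3ccccc3)c2)=C1
A5 | alternative 3 | 6-(5-benzyloxy-2,3-dimethoxyphenoxy)-2,3,4-trimethoxyphenol | COc1cc(OCc2ccccc2)cc(Oc2cc(OC)c(OC)c(OC)c2O)c1OC
A6 | alternative 3 | 4-[(Z)-2-(5-benzyloxy-2,3-dimethoxyphenoxy)ethenyl]-2,3,4-trimethoxycyclobut-2-en-1-one (racemic) | COC1=C(OC)C(OC)(/C=C\Oc2cc(OCc3ccccc3)cc(OC)c2OC)C1=O
A7 | alternative 3 | dimethyl squarate (3,4-dimethoxycyclobut-3-ene-1,2-dione) | COC1=C(OC)C(=O)C1=O
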